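The route rests on reading ring D (the 2,2-dimethyl-2H-pyran fused to the pendant benzene ring B) as an isomer of an aryl isopropyl ether with an ortho ethynyl group: C2 of ring D, carrying two methyls and the ether oxygen, is the isopropyl methine, and C3=C4 is the alkyne. A π-acid-triggered 1,5-hydride shift/6-endo cyclisation converts this open precursor into the chromene in one redox-neutral operation, forming the C2–C3 bond. The resulting bromochromene is joined to a chroman-4-one (rings A and C) by ketone α-arylation; asymmetric transfer hydrogenation with dynamic kinetic resolution sets C3 of ring C, and ortho-formylation at C8 of ring A and desilylation finish.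

Key step: step 5

Remark: the stereocenter of the target is read as (3R); 5,7-dihydroxychroman-4-one (7) is taken as a purchasable building block; atom numbers follow chromane numbering.

Step 1
Reactants: 1 2,6-dihydroxybenzaldehyde
Product: 2 2-hydroxy-6-{[tri(propan-2-yl)silyl]oxy}benzaldehyde
Conditions: TIPSCl (1.05 equiv), imidazole, CH2Cl2, 0 °C to rt
Reagents that add atoms: chlorotri(propan-2-yl)silane (TIPSCl), CC(C)[Si](Cl)(C(C)C)C(C)C
Why: Silylation of one of two equivalent phenols; the remaining hydroxyl stays chelated to the aldehyde and is shielded by the first bulky silyl group, so mono-protection should dominate.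

Step 2
Reactants: 2 2-hydroxy-6-{[tri(propan-2-yl)silyl]oxy}benzaldehyde
Product: 3 3-bromo-2-hydroxy-6-{[tri(propan-2-yl)silyl]oxy}benzaldehyde
Conditions: NBS (1.0 equiv), MeCN, −20 to 0 °C
Reagents that add atoms: N-bromosuccinimide (NBS), BrN1C(=O)CCC1=O
Why: Electrophilic aromatic bromination should go to C3, which is ortho to the free phenol and para to the silyloxy group, because the other activated carbon (C5) is blocked by the adjacent triisopropylsilyloxy group.

Step 3
Reactants: 3 3-bromo-2-hydroxy-6-{[tri(propan-2-yl)silyl]oxy}benzaldehyde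
Product: 4 3-bromo-2-(propan-2-yloxy)-6-{[tri(propan-2-yl)silyl]oxy}benzaldehyde
Conditions: 2-propanol, PPh3, DIAD, THF, 0 °C to rt
Reagents that add atoms: propan-2-ol, CC(C)O
Why: Mitsunobu etherification of an acidic chelated phenol with a secondary alcohol; the neutral conditions spare the aryl silyl ether and the aldehyde.

Step 4
Reactants: 4 3-bromo-2-(propan-2-yloxy)-6-{[tri(propan-2-yl)silyl]oxy}benzaldehyde
Product: 5 [4-bromo-2-ethynyl-3-(propan-2-yloxy)phenoxy]tri(propan-2-yl)silane
Conditions: TMSCHN2, LDA, THF, −78 °C to rt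
Reagents that add atoms: (trimethylsilyl)diazomethane, C[Si](C)(C)C=[N+]=[N-]
Why: Colvin rearrangement: the lithiated silyldiazomethane adds to the aldehyde, and loss of silanolate and N2 with 1,2-hydrogen shift gives the terminal alkyne without the carbonate/methanol medium that could cleave the aryl silyl ether.

Step 5
Reactants: 5 [4-bromo-2-ethynyl-3-(propan-2-yloxy)phenoxy]tri(propan-2-yl)silane
Product: 6 [(8-bromo-2,2-dimethyl-2H-chromen-5-yl)oxy]tri(propan-2-yl)silane
Conditions: PtI4 (10 mol%), MeCN, 120 °C, sealed tube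
Reagents that add atoms: none
Why: Proposed new method: the electrophilic platinum of PtI4 binds the terminal alkyne, whose internal carbon is made electron-poor by the two ortho oxygens, and the isopropyl methine hydrogen, held next to that carbon by the ortho relationship, migrates as hydride through a six-membered transition state (1,5-shift) to give an aryl 2-propylidene oxocarbenium ion and an alkenylplatinum unit with platinum cis to the arene. This zwitterion should collapse by attack of the platinum-bearing carbon (future C3) on the oxocarbenium carbon (future C2), which closes ring D in a 6-endo mode and releases PtI4, so the step is a redox-neutral isomerisation. The closest known reaction types are the PtI4- and gold-catalysed hydride-transfer hydroalkylation of terminal alkynes tethered to dialkyl ethers and the Lewis acid-catalysed 1,5-hydride shift/6-endo cyclisation of ortho-alkoxybenzylidene malonates to chromanes; an aryl isopropyl ether has not been paired with an ortho ethynyl group in this way. No stereocenter is formed. The step needs hydride donation from the isopropyl group only and 6-endo instead of 5-exo closure: the silyl ether has no C–H next to oxygen and its hindered oxygen is a poor nucleophile toward the activated alkyne, the bromide is inert, and a 5-exo adduct would be a platinum carbene that can still reach the same chromene by 1,2-shift of the C2 carbon.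

Step 6
Reactants: 7 5,7-dihydroxy-2,3-dihydro-4H-chromen-4-one
Product: 8 5-hydroxy-7-(methoxymethoxy)-2,3-dihydro-4H-chromen-4-one
Conditions: MOMCl (1.1 equiv), DIPEA, CH2Cl2, 0 °C to rt
Reagents that add atoms: chloromethyl methyl ether (MOMCl), COCCl
Why: Chemoselective O-alkylation of the free 7-hydroxyl; the 5-hydroxyl is deactivated by its hydrogen bond to the C4 carbonyl.

Step 7
Reactants: 8 5-hydroxy-7-(methoxymethoxy)-2,3-dihydro-4H-chromen-4-one
Product: 9 5-methoxy-7-(methoxymethoxy)-2,3-dihydro-4H-chromen-4-one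
Conditions: MeI, K2CO3, DMF, 50 °C
Reagents that add atoms: iodomethane, CI
Why: Williamson methylation of the chelated 5-hydroxyl, which needs the excess of reagent and mild heating used here.

Step 8
Reactants: 6 [(8-bromo-2,2-dimethyl-2H-chromen-5-yl)oxy]tri(propan-2-yl)silane; 9 5-methoxy-7-(methoxymethoxy)-2,3-dihydro-4H-chromen-4-one
Product: 10 rac-3-(2,2-dimethyl-5-{[tri(propan-2-yl)silyl]oxy}-2H-chromen-8-yl)-5-methoxy-7-(methoxymethoxy)-2,3-dihydro-4H-chromen-4-one
Conditions: Pd2(dba)3 (2.5 mol%), XPhos (6 mol%), K3PO4, toluene, 100 °C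
Reagents that add atoms: none
Why: Palladium-catalysed α-arylation of a ketone enolate with an aryl bromide, a known entry from chroman-4-ones to isoflavanones; the tertiary α-carbon of the product resists a second arylation, the phosphate base spares the silyl ether, and the new stereocenter is formed racemic and labile, to be set in step 9.

Step 9
Reactants: 10 rac-3-(2,2-dimethyl-5-{[tri(propan-2-yl)silyl]oxy}-2H-chromen-8-yl)-5-methoxy-7-(methoxymethoxy)-2,3-dihydro-4H-chromen-4-one
Product: 12 (3R)-3-(2,2-dimethyl-5-{[tri(propan-2-yl)silyl]oxy}-2H-chromen-8-yl)-5-methoxy-7-(methoxymethoxy)-3,4-dihydro-2H-chromene, via cis-(3R,4R)-chroman-4-ol 11 (not isolated)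
Conditions: RuCl[(R,R)-TsDPEN](p-cymene) (5 mol%), HCO2H/Et3N (5:2), EtOAc, 40 to 60 °C
Reagents that add atoms: none
Why: Noyori–Ikariya asymmetric transfer hydrogenation with dynamic kinetic resolution: C3 of the ketone epimerises through the enol in the amine buffer while the (R,R) catalyst should reduce only the matched enantiomer to the cis-(3R,4R) alcohol, whose benzylic hydroxyl (ortho and para to the ring A oxygens) ionises in formic acid and is replaced by hydride from the ruthenium hydride, a known one-pot passage from isoflavanones to isoflavans that leaves the catalyst-selected C3 configuration.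

Step 10
Reactants: 12 (3R)-3-(2,2-dimethyl-5-{[tri(propan-2-yl)silyl]oxy}-2H-chromen-8-yl)-5-methoxy-7-(methoxymethoxy)-3,4-dihydro-2H-chromene
Product: 13 (3R)-3-(2,2-dimethyl-5-{[tri(propan-2-yl)silyl]oxy}-2H-chromen-8-yl)-5-methoxy-3,4-dihydro-2H-chromen-7-ol
Conditions: NaHSO4·SiO2, CH2Cl2, rt
Reagents that add atoms: none
Why: Selective acetal hydrolysis of a phenolic methoxymethyl ether on a mildly acidic solid support, which should leave the aryl silyl ether and the chromene double bond untouched.

Step 11
Reactants: 13 (3R)-3-(2,2-dimethyl-5-{[tri(propan-2-yl)silyl]oxy}-2H-chromen-8-yl)-5-methoxy-3,4-dihydro-2H-chromen-7-ol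
Product: 15 (3R)-3-(2,2-dimethyl-5-{[tri(propan-2-yl)silyl]oxy}-2H-chromen-8-yl)-7-hydroxy-5-methoxy-3,4-dihydro-2H-chromene-8-carbaldehyde, via 8-hydroxymethyl phenol 14 (not isolated)
Conditions: MgCl2, Et3N, paraformaldehyde, MeCN, reflux
Reagents that add atoms: formaldehyde (as paraformaldehyde), C=O
Why: Casnati–Skattebøl ortho-formylation: the magnesium phenoxide delivers formaldehyde to an ortho carbon and a second formaldehyde oxidises the benzylic alkoxide; C8 should be preferred over C6 because the 5-methoxy group, turned toward C6 by the C4 methylene, shields C6 (the trend seen in electrophilic substitution of 5,7-dialkoxyflavans), and the silyl-protected ring B phenol cannot direct.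

Step 12
Reactants: 15 (3R)-3-(2,2-dimethyl-5-{[tri(propan-2-yl)silyl]oxy}-2H-chromen-8-yl)-7-hydroxy-5-methoxy-3,4-dihydro-2H-chromene-8-carbaldehyde
Product: 16 (3R)-7-hydroxy-3-(5-hydroxy-2,2-dimethyl-2H-chromen-8-yl)-5-methoxy-3,4-dihydro-2H-chromene-8-carbaldehyde (CNP0272344.1)
Conditions: TBAF, AcOH, THF, 0 °C
Reagents that add atoms: none
Why: Fluoride cleavage of the aryl silyl ether, buffered with acetic acid so that the phenolic aldehyde and the chromene are not exposed to strong base.

Compound list
1 | 2,6-dihydroxybenzaldehyde | O=Cc1c(O)cccc1O | starting material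
2 | 2-hydroxy-6-{[tri(propan-2-yl)silyl]oxy}benzaldehyde | O=Cc1c(O)cccc1O[Si](C(C)C)(C(C)C)C(C)C | intermediate
3 | 3-bromo-2-hydroxy-6-{[tri(propan-2-yl)silyl]oxy}benzaldehyde | O=Cc1c(O)c(Br)ccc1O[Si](C(C)C)(C(C)C)C(C)C | intermediate
4 | 3-bromo-2-(propan-2-yloxy)-6-{[tri(propan-2-yl)silyl]oxy}benzaldehyde | O=Cc1c(OC(C)C)c(Br)ccc1O[Si](C(C)C)(C(C)C)C(C)C | intermediate
5 | [4-bromo-2-ethynyl-3-(propan-2-yloxy)phenoxy]tri(propan-2-yl)silane | C#Cc1c(OC(C)C)c(Br)ccc1O[Si](C(C)C)(C(C)C)C(C)C | intermediate
6 | [(8-bromo-2,2-dimethyl-2H-chromen-5-yl)oxy]tri(propan-2-yl)silane | CC1(C)C=Cc2c(O[Si](C(C)C)(C(C)C)C(C)C)ccc(Br)c2O1 | intermediate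
7 | 5,7-dihydroxy-2,3-dihydro-4H-chromen-4-one | O=C1CCOc2cc(O)cc(O)c12 | starting material
8 | 5-hydroxy-7-(methoxymethoxy)-2,3-dihydro-4H-chromen-4-one | O=C1CCOc2cc(OCOC)cc(O)c12 | intermediate
9 | 5-methoxy-7-(methoxymethoxy)-2,3-dihydro-4H-chromen-4-one | O=C1CCOc2cc(OCOC)cc(OC)c12 | intermediate
10 | rac-3-(2,2-dimethyl-5-{[tri(propan-2-yl)silyl]oxy}-2H-chromen-8-yl)-5-methoxy-7-(methoxymethoxy)-2,3-dihydro-4H-chromen-4-one | O=C1C(c2ccc(O[Si](C(C)C)(C(C)C)C(C)C)c3C=CC(C)(C)Oc23)COc2cc(OCOC)cc(OC)c12 | intermediate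
11 | (3R,4R)-3-(2,2-dimethyl-5-{[tri(propan-2-yl)silyl]oxy}-2H-chromen-8-yl)-5-methoxy-7-(methoxymethoxy)-3,4-dihydro-2H-chromen-4-ol (cis) | COc1cc(OCOC)cc2c1[C@H](O)[C@H](c1ccc(O[Si](C(C)C)(C(C)C)C(C)C)c3c1OC(C)(C)C=C3)CO2 | intermediate
12 | (3R)-3-(2,2-dimethyl-5-{[tri(propan-2-yl)silyl]oxy}-2H-chromen-8-yl)-5-methoxy-7-(methoxymethoxy)-3,4-dihydro-2H-chromene | COc1cc(OCOC)cc2c1C[C@H](c1ccc(O[Si](C(C)C)(C(C)C)C(C)C)c3c1OC(C)(C)C=C3)CO2 | intermediate
13 | (3R)-3-(2,2-dimethyl-5-{[tri(propan-2-yl)silyl]oxy}-2H-chromen-8-yl)-5-methoxy-3,4-dihydro-2H-chromen-7-ol | COc1cc(O)cc2c1C[C@H](c1ccc(O[Si](C(C)C)(C(C)C)C(C)C)c3c1OC(C)(C)C=C3)CO2 | intermediate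
14 | (3R)-3-(2,2-dimethyl-5-{[tri(propan-2-yl)silyl]oxy}-2H-chromen-8-yl)-8-(hydroxymethyl)-5-methoxy-3,4-dihydro-2H-chromen-7-ol | COc1cc(O)c(CO)c2c1C[C@H](c1ccc(O[Si](C(C)C)(C(C)C)C(C)C)c3c1OC(C)(C)C=C3)CO2 | intermediate
15 | (3R)-3-(2,2-dimethyl-5-{[tri(propan-2-yl)silyl]oxy}-2H-chromen-8-yl)-7-hydroxy-5-methoxy-3,4-dihydro-2H-chromene-8-carbaldehyde | COc1cc(O)c(C=O)c2c1C[C@H](c1ccc(O[Si](C(C)C)(C(C)C)C(C)C)c3c1OC(C)(C)C=C3)CO2 | intermediate
16 | (3R)-7-hydroxy-3-(5-hydroxy-2,2-dimethyl-2H-chromen-8-yl)-5-methoxy-3,4-dihydro-2H-chromene-8-carbaldehyde | COc1cc(O)c(C=O)c2c1C[C@H](c1ccc(O)c3c1OC(C)(C)C=C3)CO2 | target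

Total step count: 12. Longest linear sequence: 10 steps (steps 1–5, then 8–12); steps 6–7 form the second branch.

Steps most likely to fail

Step 5. The hydride transfer from an aryl ether may be too slow, or the activated alkyne may be diverted into oxygen attack with loss of the isopropyl group, or into 5-exo closure. The fallback uses known chemistry that closes the same C2–C3 bond at the alkene oxidation level; it sets out from aldehyde 4 and comes back at bromochromene 6. Knoevenagel condensation of 4 with Meldrum's acid (pyrrolidinium acetate, benzene, rt) should give 5-{[3-bromo-2-(propan-2-yloxy)-6-{[tri(propan-2-yl)silyl]oxy}phenyl]methylidene}-2,2-dimethyl-1,3-dioxane-4,6-dione F1. Sc(OTf)3 (10 mol%) in 1,2-dichloroethane at 80 °C should then bring about the established 1,5-hydride shift/6-endo cyclisation of ortho-alkoxy arylidene malonates, giving 8-bromo-2,2,2',2'-tetramethyl-5-{[tri(propan-2-yl)silyl]oxy}spiro[chromane-3,5'-[1,3]dioxane]-4',6'-dione F2. Heating in DMF/water at 110 °C should open and decarboxylate the dioxanedione to racemic 8-bromo-2,2-dimethyl-5-{[tri(propan-2-yl)silyl]oxy}chromane-3-carboxylic acid F3. Kochi oxidative decarboxylation (Pb(OAc)4, Cu(OAc)2, pyridine, benzene, 80 °C) should then give 6; C3=C4 is the only possible position for the double bond because C2 carries no hydrogen.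

Step 9. Enantiopurity may erode if the benzylic cation loses the C3 proton and the resulting isoflavene is re-protonated before hydride capture, and the acid-sensitive chromene may be damaged in warm formic acid. The fallback sets out from isoflavanone 10 and comes back at isoflavan 12. The transfer hydrogenation is run with the same catalyst and HCO2Na in water/EtOAc at rt so that it stops at the cis alcohol 11, which is isolated. The hydroxyl is then removed in a separate ionic deoxygenation with Et3SiH and BF3·OEt2 in CH2Cl2 at −78 °C; there, hydride capture should outrun proton loss, and any isoflavene that forms is not reduced and so cannot lower the enantiopurity of 12. This fallback makes no compound outside the list (F0).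

Step 11. Site selectivity between C8 and C6 of ring A may be poor. The fallback replaces the phenoxide-directed formylation by halogenation and metalation; it sets out from methoxymethyl ether 12 and comes back at aldehyde 15. Bromination with NBS (1.0 equiv, CH2Cl2, −78 °C), which in 5,7-dialkoxyflavans goes to C8 and should be much faster on the trioxygenated ring A than on the chromene double bond, should give (3R)-8-bromo-3-(2,2-dimethyl-5-{[tri(propan-2-yl)silyl]oxy}-2H-chromen-8-yl)-5-methoxy-7-(methoxymethoxy)-3,4-dihydro-2H-chromene F4. Bromine–lithium exchange (n-BuLi, THF, −78 °C) and quench with DMF should give (3R)-3-(2,2-dimethyl-5-{[tri(propan-2-yl)silyl]oxy}-2H-chromen-8-yl)-5-methoxy-7-(methoxymethoxy)-3,4-dihydro-2H-chromene-8-carbaldehyde F5. Removal of the methoxymethyl group with NaHSO4·SiO2 in CH2Cl2 then gives 15.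

Further compounds
F1 | step 5 | 5-{[3-bromo-2-(propan-2-yloxy)-6-{[tri(propan-2-yl)silyl]oxy}phenyl]methylidene}-2,2-dimethyl-1,3-dioxane-4,6-dione | CC(C)Oc1c(Br)ccc(O[Si](C(C)C)(C(C)C)C(C)C)c1C=C1C(=O)OC(C)(C)OC1=O
F2 | step 5 | 8-bromo-2,2,2',2'-tetramethyl-5-{[tri(propan-2-yl)silyl]oxy}spiro[chromane-3,5'-[1,3]dioxane]-4',6'-dione | CC1(C)Oc2c(Br)ccc(O[Si](C(C)C)(C(C)C)C(C)C)c2CC13C(=O)OC(C)(C)OC3=O
F3 | step 5 | rac-8-bromo-2,2-dimethyl-5-{[tri(propan-2-yl)silyl]oxy}chromane-3-carboxylic acid | CC1(C)Oc2c(Br)ccc(O[Si](C(C)C)(C(C)C)C(C)C)c2CC1C(O)=O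
F0 | step 9 | none | none
F4 | step 11 | (3R)-8-bromo-3-(2,2-dimethyl-5-{[tri(propan-2-yl)silyl]oxy}-2H-chromen-8-yl)-5-methoxy-7-(methoxymethoxy)-3,4-dihydro-2H-chromene | COc1cc(OCOC)c(Br)c2c1C[C@H](c1ccc(O[Si](C(C)C)(C(C)C)C(C)C)c3c1OC(C)(C)C=C3)CO2
F5 | step 11 | (3R)-3-(2,2-dimethyl-5-{[tri(propan-2-yl)silyl]oxy}-2H-chromen-8-yl)-5-methoxy-7-(methoxymethoxy)-3,4-dihydro-2H-chromene-8-carbaldehyde | COc1cc(OCOC)c(C=O)c2c1C[C@H](c1ccc(O[Si](C(C)C)(C(C)C)C(C)C)c3c1OC(C)(C)C=C3)CO2
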